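**Retrosynthetic overview**

- The strategy rests on the C2 substituent of the imidazole ring. It begins with a CH2 bonded to the amidine carbon C2 (between N1 and N3) and continues with three more CH2 groups and the ester oxygen, so it is a 2-methyl group lengthened by a three-carbon oxygenated electrophile.
- Last operations: O-acetylation of the primary alcohol, preceded by removal of the N-SEM and O-TBS groups in one acid treatment.
- Key disconnection: the bond between the first and second carbons of the C2 chain, made by lateral lithiation of the 2-methyl group of an N-SEM 2,5-dimethyl-4-(arylethyl)imidazole and alkylation with (3-bromopropoxy)(tert-butyl)dimethylsilane.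
- The C4–CH2 bond comes from a B-alkyl Suzuki–Miyaura coupling of an N-SEM 4-iodo-2,5-dimethylimidazole with the 9-BBN adduct of 3,4-dimethoxystyrene. The iodide comes from 2,4-dimethylimidazole by C5 iodination and N-protection.
- No ring is formed: the imidazole and benzene rings are bought intact, and the target has no stereocenter.

Key step: step 4

Abbreviations: SEM = [2-(trimethylsilyl)ethoxy]methyl; TBS = tert-butyldimethylsilyl; 9-BBN = 9-borabicyclo[3.3.1]nonane; dppf = 1,1'-bis(diphenylphosphino)ferrocene.

Assumption: N-alkylation of the imidazolide of 2 is taken to go mainly at the nitrogen remote from iodine (the one next to the ring methyl group), giving 4 as drawn. The minor N-regioisomer is removed by chromatography; it would lead to the same target, because the SEM group is lost at the end.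

**Step 1**
Reactants: 1 2,4-dimethyl-1H-imidazole
Product: 2 4-iodo-2,5-dimethyl-1H-imidazole
Conditions: N-iodosuccinimide (1.05 equiv), MeCN, 0 °C → rt, dark
Reagents that add atoms: N-iodosuccinimide, O=C1CCC(=O)N1I
Why: Electrophilic aromatic iodination of the electron-rich imidazole, in which C5 is the only unsubstituted ring carbon, so iodine can enter only there and both methyl groups are untouched.

**Step 2**
Reactants: 2 4-iodo-2,5-dimethyl-1H-imidazole
Product: 4 4-iodo-2,5-dimethyl-1-{[2-(trimethylsilyl)ethoxy]methyl}-1H-imidazole, via sodium imidazolide 3 (not isolated)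
Conditions: NaH (1.2 equiv), THF–DMF, 0 °C; then SEMCl (1.1 equiv), 0 °C → rt; chromatography
Reagents that add atoms: 2-(trimethylsilyl)ethoxymethyl chloride (SEMCl), C[Si](C)(C)CCOCCl
Why: SN2 N-alkylation of the sodium imidazolide by the chloromethyl ether should go mainly at the nitrogen remote from the electron-withdrawing and larger iodine, and the SEM group removes the acidic N–H before the organometallic steps.

**Step 3**
Reactants: 4 4-iodo-2,5-dimethyl-1-{[2-(trimethylsilyl)ethoxy]methyl}-1H-imidazole; 5 3,4-dimethoxystyrene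
Product: 7 4-[2-(3,4-dimethoxyphenyl)ethyl]-2,5-dimethyl-1-{[2-(trimethylsilyl)ethoxy]methyl}-1H-imidazole, via alkylborane 6 (not isolated)
Conditions: 5, 9-BBN (0.5 M in THF), 0 °C → rt; then 4, PdCl2(dppf) (5 mol %), 3 M aq NaOH, THF, 65 °C
Reagents that add atoms: none
Why: Anti-Markovnikov hydroboration of the styrene gives the primary B-alkyl-9-BBN, which in a B-alkyl Suzuki–Miyaura coupling transfers its alkyl group as the hydroxyborate to the heteroarylpalladium iodide formed from 4 and zerovalent palladium, the wide bite angle of dppf favouring reductive elimination over β-hydride elimination.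

**Step 4**
Reactants: 7 4-[2-(3,4-dimethoxyphenyl)ethyl]-2,5-dimethyl-1-{[2-(trimethylsilyl)ethoxy]methyl}-1H-imidazole; 8 (3-bromopropoxy)(tert-butyl)dimethylsilane
Product: 10 2-{4-[(tert-butyldimethylsilyl)oxy]butyl}-4-[2-(3,4-dimethoxyphenyl)ethyl]-5-methyl-1-{[2-(trimethylsilyl)ethoxy]methyl}-1H-imidazole (N-SEM O-TBS cypholophine), via lithiomethyl imidazole 9 (not isolated)
Conditions: n-BuLi (1.05 equiv), THF, −78 °C, 1 h; then 8 (1.3 equiv), −78 → 0 °C
Reagents that add atoms: none
Why: n-Butyllithium removes a proton from the 2-methyl group to give the 2-lithiomethyl species 9, an aza-enolate whose charge is shared with N3 and whose lithium is held by the SEM ether oxygen on N1, and this primary carbanion displaces bromide from 8 in an SN2 reaction, joining the first and second carbons of the C2 chain. The closest known reaction type is the lateral lithiation and alkylation of N-protected 2-methylimidazoles (and of 2-picoline) with primary alkyl halides. No ring is closed and no stereocenter is formed. The step needs site selectivity among three sets of side-chain protons: only the anion at the 2-methyl group is conjugated with the C2=N3 bond, whereas an anion at the 5-methyl group or at the CH2 on C4 could delocalise only onto ring carbon, and ring lithiation is excluded because C2, C4 and C5 all carry carbon substituents. Ortho-lithiation of the dimethoxybenzene ring is too slow at −78 °C to compete, and in 8 the silyl ether is inert, so the primary C–Br carbon is the only electrophilic site. After alkylation the remaining CH2 is less acidic than the original methyl group, which limits a second alkylation.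

**Step 5**
Reactants: 10 N-SEM O-TBS cypholophine
Product: 13 4-{4-[2-(3,4-dimethoxyphenyl)ethyl]-5-methyl-1H-imidazol-2-yl}butan-1-ol (cypholophine), via N-SEM alcohol 11 (not isolated), via N-hydroxymethyl imidazole 12 (not isolated)
Conditions: 3 M aq HCl, EtOH, 80 °C; basic work-up (pH 10)
Reagents that add atoms: none
Why: Acid-catalysed solvolysis first cleaves the primary O–TBS ether and then, on heating, the N–CH2–O aminal of the SEM group with loss of 2-(trimethylsilyl)ethanol, and the N-hydroxymethyl intermediate gives up formaldehyde on basic work-up, while the aryl methyl ethers and the imidazole ring withstand hot dilute HCl.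

**Step 6**
Reactants: 13 cypholophine
Product: 14 4-{4-[2-(3,4-dimethoxyphenyl)ethyl]-5-methyl-1H-imidazol-2-yl}butyl acetate (O-acetylcypholophine)
Conditions: Ac2O (1.2 equiv), pyridine, 0 °C → rt; sat. aq NaHCO3 work-up
Reagents that add atoms: acetic anhydride, CC(=O)OC(C)=O
Why: Acylation of the primary alcohol by acetic anhydride with pyridine as base and nucleophilic catalyst, in which any N-acetylimidazole formed at the ring nitrogen is itself an acyl donor and is hydrolysed in the bicarbonate work-up, so only the O-acetate should remain.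

**Compound list**

1 | 2,4-dimethyl-1H-imidazole | Cc1c[nH]c(C)n1 | starting material
2 | 4-iodo-2,5-dimethyl-1H-imidazole | Cc1nc(I)c(C)[nH]1 | intermediate
3 | sodium 4-iodo-2,5-dimethylimidazol-1-ide | Cc1nc(I)c(C)[n-]1.[Na+] | intermediate
4 | 4-iodo-2,5-dimethyl-1-{[2-(trimethylsilyl)ethoxy]methyl}-1H-imidazole | Cc1nc(I)c(C)n1COCC[Si](C)(C)C | intermediate
5 | 3,4-dimethoxystyrene | C=Cc1ccc(OC)c(OC)c1 | starting material
6 | 9-[2-(3,4-dimethoxyphenyl)ethyl]-9-borabicyclo[3.3.1]nonane | COc1ccc(CCB2C3CCCC2CCC3)cc1OC | intermediate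
7 | 4-[2-(3,4-dimethoxyphenyl)ethyl]-2,5-dimethyl-1-{[2-(trimethylsilyl)ethoxy]methyl}-1H-imidazole | COc1ccc(CCc2nc(C)n(COCC[Si](C)(C)C)c2C)cc1OC | intermediate
8 | (3-bromopropoxy)(tert-butyl)dimethylsilane | CC(C)(C)[Si](C)(C)OCCCBr | starting material
9 | 4-[2-(3,4-dimethoxyphenyl)ethyl]-2-(lithiomethyl)-5-methyl-1-{[2-(trimethylsilyl)ethoxy]methyl}-1H-imidazole | COc1ccc(CCc2nc(C[Li])n(COCC[Si](C)(C)C)c2C)cc1OC | intermediate
10 | 2-{4-[(tert-butyldimethylsilyl)oxy]butyl}-4-[2-(3,4-dimethoxyphenyl)ethyl]-5-methyl-1-{[2-(trimethylsilyl)ethoxy]methyl}-1H-imidazole (N-SEM O-TBS cypholophine) | COc1ccc(CCc2nc(CCCCO[Si](C)(C)C(C)(C)C)n(COCC[Si](C)(C)C)c2C)cc1OC | intermediate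
11 | 4-{4-[2-(3,4-dimethoxyphenyl)ethyl]-5-methyl-1-{[2-(trimethylsilyl)ethoxy]methyl}-1H-imidazol-2-yl}butan-1-ol (N-SEM cypholophine) | COc1ccc(CCc2nc(CCCCO)n(COCC[Si](C)(C)C)c2C)cc1OC | intermediate
12 | 4-{4-[2-(3,4-dimethoxyphenyl)ethyl]-1-(hydroxymethyl)-5-methyl-1H-imidazol-2-yl}butan-1-ol | COc1ccc(CCc2nc(CCCCO)n(CO)c2C)cc1OC | intermediate
13 | 4-{4-[2-(3,4-dimethoxyphenyl)ethyl]-5-methyl-1H-imidazol-2-yl}butan-1-ol (cypholophine) | COc1ccc(CCc2nc(CCCCO)[nH]c2C)cc1OC | intermediate
14 | 4-{4-[2-(3,4-dimethoxyphenyl)ethyl]-5-methyl-1H-imidazol-2-yl}butyl acetate (O-acetylcypholophine) | COc1ccc(CCc2nc(CCCCOC(C)=O)[nH]c2C)cc1OC | target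

**Step count**

Total: 6 steps. Longest linear sequence: 6 steps (1 → 2 → 4 → 7 → 10 → 13 → 14); 5 and 8 enter as purchased reagents.

**Steps most likely to fail**

1. Step 4 (key step). The lithiomethyl anion may act as a base toward the bromide (E2 loss of HBr), or the SN2 displacement may be too slow at low temperature, so that 7 is recovered after quench. The fallback sets out from 7 and comes back at 10. The same anion 9 is added at −78 °C to commercial 3-[(tert-butyldimethylsilyl)oxy]propanal (CC(C)(C)[Si](C)(C)OCCC=O). Carbonyl addition is faster than alkylation and cannot be diverted into elimination. It should give the racemic secondary alcohol 4-[(tert-butyldimethylsilyl)oxy]-1-{4-[2-(3,4-dimethoxyphenyl)ethyl]-5-methyl-1-SEM-imidazol-2-yl}butan-2-ol F1. MsCl and Et3N in CH2Cl2 convert it into the methanesulfonate F2, which is not isolated. DBU eliminates it to the ring-conjugated (E)-2-(but-1-enyl)imidazole F3. Hydrogenation (H2, Pd/C, EtOAc) saturates the alkene and removes the temporary stereocenter, giving 10.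

2. Step 3. Oxidative addition into the electron-rich C4–I bond, flanked by N3 and the 5-methyl group, may be slow. The basic N3 may also bind palladium, and protodeiodination or β-hydride elimination from the alkylpalladium intermediate may take over. The fallback sets out from 4 and comes back at 7. Sonogashira coupling of 4 with commercial 4-ethynyl-1,2-dimethoxybenzene (C#Cc1ccc(OC)c(OC)c1) under PdCl2(PPh3)2, CuI and Et3N in DMF at 60 °C uses a copper acetylide that transmetallates quickly and carries no β-hydrogen. It should give the alkyne 4-[(3,4-dimethoxyphenyl)ethynyl]-2,5-dimethyl-1-SEM-imidazole F4. Hydrogenation (H2, Pd/C, EtOAc) reduces the triple bond to the CH2CH2 bridge of 7.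

3. Step 5. The protonated imidazolium may resist ionisation of the aminal, so the reaction may stall at 11 or 12. Formaldehyde set free in hot acid may be captured by the electron-rich dimethoxybenzene ring. The polar amino alcohol 13 may also be lost to the aqueous phase. The fallback sets out from 10 and comes back at 14, bypassing 13, by staging the endgame. Bu4NF (1.1 equiv, THF, rt) cleaves only the silyl ether, and 11 is isolated. Ac2O in pyridine acetylates it, with no ring N–H present, to N-SEM O-acetylcypholophine F5. Trifluoroacetic acid in CH2Cl2 (rt to 40 °C), an anhydrous medium that spares the ester, cleaves the SEM aminal to the N-hydroxymethyl acetate F6, which is not isolated. F6 gives up formaldehyde only during the aqueous NaHCO3–THF work-up, where it is not an activated electrophile, and delivers 14.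

**Further compounds**

F1 | step 4 | 4-[(tert-butyldimethylsilyl)oxy]-1-{4-[2-(3,4-dimethoxyphenyl)ethyl]-5-methyl-1-{[2-(trimethylsilyl)ethoxy]methyl}-1H-imidazol-2-yl}butan-2-ol (racemic) | COc1ccc(CCc2nc(CC(O)CCO[Si](C)(C)C(C)(C)C)n(COCC[Si](C)(C)C)c2C)cc1OC
F2 | step 4 | 4-[(tert-butyldimethylsilyl)oxy]-1-{4-[2-(3,4-dimethoxyphenyl)ethyl]-5-methyl-1-{[2-(trimethylsilyl)ethoxy]methyl}-1H-imidazol-2-yl}butan-2-yl methanesulfonate (racemic) | COc1ccc(CCc2nc(CC(OS(C)(=O)=O)CCO[Si](C)(C)C(C)(C)C)n(COCC[Si](C)(C)C)c2C)cc1OC
F3 | step 4 | 2-[(E)-4-[(tert-butyldimethylsilyl)oxy]but-1-en-1-yl]-4-[2-(3,4-dimethoxyphenyl)ethyl]-5-methyl-1-{[2-(trimethylsilyl)ethoxy]methyl}-1H-imidazole | COc1ccc(CCc2nc(/C=C/CCO[Si](C)(C)C(C)(C)C)n(COCC[Si](C)(C)C)c2C)cc1OC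
F4 | step 3 | 4-[(3,4-dimethoxyphenyl)ethynyl]-2,5-dimethyl-1-{[2-(trimethylsilyl)ethoxy]methyl}-1H-imidazole | COc1ccc(C#Cc2nc(C)n(COCC[Si](C)(C)C)c2C)cc1OC
F5 | step 5 | 4-{4-[2-(3,4-dimethoxyphenyl)ethyl]-5-methyl-1-{[2-(trimethylsilyl)ethoxy]methyl}-1H-imidazol-2-yl}butyl acetate | COc1ccc(CCc2nc(CCCCOC(C)=O)n(COCC[Si](C)(C)C)c2C)cc1OC
F6 | step 5 | 4-{4-[2-(3,4-dimethoxyphenyl)ethyl]-1-(hydroxymethyl)-5-methyl-1H-imidazol-2-yl}butyl acetate | COc1ccc(CCc2nc(CCCCOC(C)=O)n(CO)c2C)cc1OC
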